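## Structural features

The target (C24H14O11) is an achiral, fully aromatic phlorotannin. A pendant 3,5-dihydroxyphenyl ether (ring E) sits on a pentaoxygenated benzene (ring A), which is fused through a 1,4-dioxin (ring B) to a dibenzofuran (rings C and D). Ring A is labelled A1 (O–ring E), A2 (OH), A3 (its only C–H), A4 (OH), A5 and A6 (dioxin oxygens). Rings C and D keep dibenzofuran locants, so the dioxin bonds are A5–O–C1 (C1 is next to the ring-fusion carbon C9b) and A6–O–C2 (C2 is next to C3–OH), with further hydroxyls at C3, C7 and C9. There is no stereocentre and no hindered axis, so every selectivity question is one of regiochemistry. The seven free phenols on electron-rich rings make the final compound prone to air oxidation, whereas the diaryl ether, dioxin and furan C–O bonds are robust. The real difficulty is twofold: five contiguous oxygenated carbons on ring A must be told apart, and the dioxin must close in one orientation although both of its partners are unsymmetrical. Ring A has a local symmetry that helps: A6 is flanked by A5 and A1, which are flanked by A4 and A2, both hydroxyls in the target, so only "central oxygen (A6) versus flanking oxygens" and "which flank carries ring E" matter. The key step exploits the array A5–A6–A1–A2, whose four oxygenated carbons map onto squaric acid, while A3–H and A4–O come from an alkoxyvinyl unit; the ring expansion forms the A5–A4 bond and releases the A5 oxygen as the only free hydroxyl.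

## Logic of the disconnections

28 ⇒ 27. The seven phenolic O–H bonds are traced back to five O–CH3 bonds, one O–CH2CH3 bond and one O–CH2OCH3 bond. The heptaphenol is the most oxidation-prone compound and should exist only at the end. All earlier intermediates are then stable ethers. The forward step needs one Lewis acid that removes all seven groups, including the ethyl ether, without touching the aryl–O–aryl bonds.

27 ⇒ 23 + 26. The bond cut is the ring E carbon–oxygen bond at A1. At this stage A1–OH is the only free hydroxyl, and ring E is a symmetrical aryl group. The pentacyclic core is freed of its sixth ring. The forward step must arylate a hydroxyl flanked by two oxygen substituents, which calls for a trivalent-iodine aryl donor and not a metal-catalysed coupling.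

23 ⇒ 22. The bond cut is O(A6)–C2, which opens the dioxin. In 22 only the A6 oxygen can reach C2 through a six-membered ring; the A1 oxygen would need a seven-membered ring. The orientation of the dioxin is therefore set by connectivity and not by reagent control. The forward step is a C–O coupling at an electron-rich, di-ortho-substituted aryl sulfonate.

22 ⇒ 21. Two O–benzyl bonds are cut. The A6 and A1 oxygens are unmasked together because the ring-size argument above makes it unnecessary to tell them apart. The forward hydrogenolysis must spare the aryl triflate, the acetal and the alkyl aryl ethers.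

21 ⇒ 10 + 20. The bond cut is O(A5)–C1. Compound 10 has exactly one free hydroxyl, so this union decides which ring A oxygen is joined to the ring-fusion side of ring C. Because of the local symmetry of ring A, using that hydroxyl for C1 and not for ring E gives the same final constitution, but it turns the dioxin regiochemistry into a matter of connectivity. If ring E were put on first, the two benzyl-marked oxygens would have to be distinguished in an intermolecular dioxin annulation, for which no control element exists. The forward step forms a tetra-ortho-substituted diaryl ether and needs a C1 leaving group far more reactive than the handle at C2.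

10 ⇒ 7. The bond cut is the ring A C–C bond A5–A4; in the retron the C1–C4 σ bond of a cyclobutenone is restored. This traces a pentaoxygenated arene with five differently tagged oxygens to a four-membered ring assembled in one flask. The forward step needs the alkoxyvinyl group to rotate inward during ring opening.

7 ⇒ 3 + 4. The bonds cut are the C4–vinyl C–C bond and the acetal O–CH2 bond. Compound 3 is symmetrical, so the addition has no regiochemical issue. The forward step needs a configurationally stable (Z)-vinyllithium and capping of the tertiary alkoxide before the acid-labile carbinol is ever isolated.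

3 ⇒ 1 + 2. The two ester C–O bonds are cut, which returns 1 and two molecules of 2, both commercial. The forward step must drive a double condensation to completion, so water has to be removed as it forms.

20 ⇒ 18 ⇒ 17 ⇒ 16. The bonds cut are the iodine–dummy-aryl bond, the O–S bond at C2 and the C1–I bond. The C2 hydroxyl of 16 directs iodine to C1, its only free ortho position (C3 and the para position C4a are blocked), and then becomes the leaving group for dioxin closure. Both dioxin-forming positions of ring C are thus functionalised and differentiated from one hydroxyl. The forward oxidation to trivalent iodine must not let the electron-rich ring D act as the arene partner.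

16 ⇒ 14 ⇒ 13 ⇒ 11 + 12. The bonds cut are C2–O (back to a formyl C–C bond), the biaryl bond C9a–C9b and the ether bond C4a–O. The formyl group serves twice: it activates the para fluoride of 11 for substitution and later becomes the C2 oxygen. The two ortho C–H positions of the aryloxy ring in 13 are equivalent, so the dibenzofuran can form as one isomer only.

26 ⇒ 24. The iodine–dummy-aryl bond is cut, leading to a commercial iodoarene.

## Other disconnections considered

Alternative 1: The cut is the biaryl bond C9a–C9b and one furan C–O bond. In the forward step a ring carbon of phloroglucinol A3 adds, under acid, to 2,6-dimethoxy-1,4-benzoquinone A2, which acts as an aryl cation equivalent; cyclodehydration then closes the furan to 1,3-dimethoxydibenzo[b,d]furan-2,7,9-triol A1.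
- In its favour: both partners are symmetrical and cheap, so the step has no regiochemical issue and delivers rings C and D with all their oxygens in one operation. On step economy for the dibenzofuran it is better than the chosen plan, which needs three steps to reach 16.
- Against it here: A1 carries its own oxygens at C1 and C2, whereas a squarate-derived ring A also brings both dioxin oxygens, so the polarity of the two halves does not match. The C1 and C3 methyl ethers of A1 have different fates but are not differentiated, and three phenols are left unmasked.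
- Comparison: it solves rings C and D but leaves ring A and the dioxin orientation open, which are the problems the chosen key step and the use of 10 address. Mechanistically it is an acid-mediated conjugate arylation whose scope is less predictable than the substitution and direct arylation used for 13 and 14.

Alternative 2: The cut is both aryl C–O bonds of the dioxin on ring A. In the forward step fluoride releases 3-(3,5-dimethoxyphenoxy)-4,6-dimethoxybenzyne A6 from a silyl triflate, and A6 adds across the two carbonyl oxygens of 3,7,9-trimethoxydibenzo[b,d]furan-1,2-dione A5 to give the heptamethyl ether A4.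
- In its favour: it is the most convergent union, forming both dioxin bonds in one neutral step where the chosen plan needs steps 10 to 12. It ends in an ether, A4, that needs the same kind of global dealkylation as 27, so the two plans are equal on that point.
- Against it here: the triple bond of A6 is flanked by oxygen substituents on both sides and is only weakly polarised, so both orientations of the cycloaddition are expected. The precursor of A6 is a pentaoxygenated ortho-silyl aryl triflate that is long to make, and A5 is a sensitive ortho-quinone.
- Comparison: better on convergence, worse on control. The chosen plan fixes the orientation by ring size in step 12, which the cycloaddition cannot do.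

Alternative 3: The cut is C7–C8 of ring D. In the forward step methoxide turns the acetyl methyl of methyl 2-[3-acetyl-5-(benzyloxy)-4,6-dimethoxy-1-benzofuran-2-yl]acetate A8 into an enolate that attacks the ester; enolisation gives 2-(benzyloxy)-1,3-dimethoxydibenzo[b,d]furan-7,9-diol A7.
- In its favour: the polyketide-type closure is regiochemically unambiguous and likely at least as reliable as the direct arylation of step 5. A7 also arrives with a uniquely benzylated C2 oxygen, a differentiation the chosen plan has to create by iodination of 16.
- Against it here: A8 is itself a multistep target. The step builds ring D, the least demanding ring, which the chosen plan buys as 12. Ring C of A7 again brings oxygen at C1 and C2, the same polarity mismatch as in alternative 1.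
- Comparison: equal or better on the reliability of its single key step, clearly worse on overall step economy, and silent on ring A and on the dioxin orientation.

Key step: step 3

Assumption: compound 11 is taken to be a catalogue building block.

## Route

Step 1
Reactants: 1 squaric acid; 2 benzyl alcohol (two molecules are incorporated)
Product: 3 dibenzyl squarate [3,4-bis(benzyloxy)cyclobut-3-ene-1,2-dione]
Conditions: BnOH (2.5 equiv), toluene, reflux, Dean–Stark
Reagents that add atoms: benzyl alcohol (second equivalent), OCc1ccccc1
Why: Twofold Fischer-type esterification of the strongly acidic vinylogous diacid, autocatalysed by the substrate; each hydroxyl of 1 condenses with one molecule of benzyl alcohol and azeotropic removal of the two equivalents of water drives the reaction to the diester.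

Step 2
Reactants: 3 dibenzyl squarate; 4 (Z)-1-bromo-2-ethoxyethene
Product: 7 rac-2,3-bis(benzyloxy)-4-[(Z)-2-ethoxyethenyl]-4-(methoxymethoxy)cyclobut-2-en-1-one, via vinyllithium 5 (not isolated), via lithium alkoxide 6 (not isolated)
Conditions: t-BuLi (2 equiv), THF, −78 °C; then 3, −78 °C; then MOMCl, −78 → 0 °C
Reagents that add atoms: chloromethyl methyl ether (MOMCl), COCCl
Why: Bromine–lithium exchange proceeds with retention and the cis oxygen chelates lithium, so 5 should neither isomerise nor eliminate; it adds 1,2 to either of the two equivalent carbonyls of 3, and O-alkylation of alkoxide 6 in the same flask avoids the acid-labile carbinol. The new quaternary centre is racemic and is destroyed in step 3.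

Step 3
Reactants: 7 rac-2,3-bis(benzyloxy)-4-[(Z)-2-ethoxyethenyl]-4-(methoxymethoxy)cyclobut-2-en-1-one
Product: 10 2,3-bis(benzyloxy)-6-ethoxy-4-(methoxymethoxy)phenol, via dienylketene 8 (not isolated), via cyclohexadienone 9 (not isolated)
Conditions: toluene (degassed, dilute), 110 °C, Ar
Reagents that add atoms: none
Why: Heating should open the cyclobutenone by a thermal conrotatory 4π cleavage of the C1–C4 bond to dienylketene 8; the closest precedent is the Moore rearrangement of squarate-derived 4-alkenyl-4-alkoxycyclobutenones. The ketene carbon then bonds to the ethoxy-bearing vinyl carbon in a thermal disrotatory 6π electrocyclisation, the only ring closure of the step, which forms ring A as cyclohexadienone 9. Enolisation of 9 gives phenol 10 and erases the transient sp3 carbon, so no stereocentre survives and the racemic nature of 7 is irrelevant. The selectivity required is torquoselectivity: the ethoxyvinyl group must rotate inward, cis to the ketene. The methoxymethoxy donor on the quaternary carbon secures this, because an oxygen lone pair prefers outward rotation, where it overlaps with the σ* orbital of the breaking bond. Ring opening is reversible, so a ketene of the wrong geometry should re-close and be funnelled to the productive isomer, while strain release and aromatisation make the overall change irreversible. The Z enol ether places OEt inside the closing triene but cannot change the outcome, since either geometry leads to the same dienone carbon. The product carries one free hydroxyl (A5), two benzyl ethers (A6, A1), one acetal (A2) and one ethyl ether (A4).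

Step 4
Reactants: 11 5-bromo-4-fluoro-2-methoxybenzaldehyde; 12 3,5-dimethoxyphenol
Product: 13 5-bromo-4-(3,5-dimethoxyphenoxy)-2-methoxybenzaldehyde
Conditions: K2CO3, DMF, 80 °C
Reagents that add atoms: none
Why: Nucleophilic aromatic substitution of the fluoride para to the formyl group by the phenoxide; the bromide is not activated and stays.

Step 5
Reactants: 13 5-bromo-4-(3,5-dimethoxyphenoxy)-2-methoxybenzaldehyde
Product: 14 3,7,9-trimethoxydibenzo[b,d]furan-2-carbaldehyde
Conditions: Pd(OAc)2 (cat.), PCy3·HBF4, K2CO3, DMA, 130 °C
Reagents that add atoms: none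
Why: Intramolecular direct arylation: zerovalent palladium inserts into the C–Br bond and a carbonate-assisted concerted metalation–deprotonation closes the furan. The two ortho C–H positions of the aryloxy ring are equivalent, so only one dibenzofuran can form.

Step 6
Reactants: 14 3,7,9-trimethoxydibenzo[b,d]furan-2-carbaldehyde
Product: 16 3,7,9-trimethoxydibenzo[b,d]furan-2-ol, via aryl formate 15 (not isolated)
Conditions: mCPBA, CH2Cl2, 0 °C → rt; then K2CO3 (cat.), MeOH
Reagents that add atoms: 3-chloroperoxybenzoic acid (mCPBA), OOC(=O)c1cccc(Cl)c1
Why: Dakin-type Baeyer–Villiger oxidation; the electron-rich aryl group (ortho and para oxygen donors) migrates in preference to hydrogen, and the formate is methanolysed.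

Step 7
Reactants: 16 3,7,9-trimethoxydibenzo[b,d]furan-2-ol
Product: 17 1-iodo-3,7,9-trimethoxydibenzo[b,d]furan-2-ol
Conditions: I2, NaHCO3, THF/H2O, 0 °C → rt
Reagents that add atoms: iodine, II
Why: Electrophilic iodination of the phenoxide, which outpaces the aryl ether rings; C1 is its only free ortho position because C3 carries OMe and the para position C4a is part of the furan.

Step 8
Reactants: 17 1-iodo-3,7,9-trimethoxydibenzo[b,d]furan-2-ol
Product: 18 1-iodo-3,7,9-trimethoxydibenzo[b,d]furan-2-yl trifluoromethanesulfonate
Conditions: Tf2O, pyridine, CH2Cl2, 0 °C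
Reagents that add atoms: trifluoromethanesulfonic anhydride, O=S(=O)(OS(=O)(=O)C(F)(F)F)C(F)(F)F
Why: O-sulfonylation of the phenol; the triflate is the latent leaving group at C2 for dioxin closure.

Step 9
Reactants: 18 1-iodo-3,7,9-trimethoxydibenzo[b,d]furan-2-yl trifluoromethanesulfonate
Product: 20 [3,7,9-trimethoxy-2-(trifluoromethanesulfonyloxy)dibenzo[b,d]furan-1-yl](2,4,6-trimethoxyphenyl)iodonium 4-methylbenzenesulfonate, via iodine diacetate 19 (not isolated)
Conditions: NaBO3·4H2O, AcOH, 45 °C; then 1,3,5-trimethoxybenzene, TsOH·H2O, CH2Cl2, 0 °C → rt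
Reagents that add atoms: 1,3,5-trimethoxybenzene, COc1cc(OC)cc(OC)c1; 4-methylbenzenesulfonic acid, Cc1ccc(S(=O)(=O)O)cc1
Why: Peracid oxidation of the aryl iodide to the trivalent-iodine diacetate, then acid-triggered electrophilic substitution on trimethoxybenzene (standard diaryliodonium salt synthesis). The diacetate is unreactive toward arenes until acid is added, and the dummy arene is already present then, so it should outcompete ring D of a second molecule.

Step 10
Reactants: 10 2,3-bis(benzyloxy)-6-ethoxy-4-(methoxymethoxy)phenol; 20 dibenzofuranyl(trimethoxyphenyl)iodonium tosylate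
Product: 21 1-[2,3-bis(benzyloxy)-6-ethoxy-4-(methoxymethoxy)phenoxy]-3,7,9-trimethoxydibenzo[b,d]furan-2-yl trifluoromethanesulfonate
Conditions: K2CO3, MeCN, 50 °C, Ar
Reagents that add atoms: none
Why: Metal-free O-arylation with a diaryliodonium salt: the phenoxide exchanges onto trivalent iodine and ligand coupling transfers the ortho-substituted, less electron-rich dibenzofuranyl group while the trimethoxyphenyl dummy leaves as its iodide. This reaction type tolerates di-ortho substitution on both partners, and the single free hydroxyl of 10 fixes the A5–O–C1 bond.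

Step 11
Reactants: 21 the diaryl ether triflate
Product: 22 1-[6-ethoxy-2,3-dihydroxy-4-(methoxymethoxy)phenoxy]-3,7,9-trimethoxydibenzo[b,d]furan-2-yl trifluoromethanesulfonate
Conditions: H2 (1 atm), Pd/C, EtOAc, rt
Reagents that add atoms: none
Why: Hydrogenolysis of the two benzyl aryl ethers; without added base the aryl triflate, the acetal and the alkyl aryl ethers should be inert.

Step 12
Reactants: 22 the catechol triflate
Product: 23 pentacyclic dioxin phenol ([1]benzofuro[3,2-a]oxanthrene core; A1–OH free, A2–OCH2OCH3, A4–OEt, OMe at C3, C7 and C9)
Conditions: Pd(OAc)2 (cat.), tBuXPhos, K3PO4, toluene, 100 °C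
Reagents that add atoms: none
Why: Intramolecular Buchwald–Hartwig etherification: zerovalent palladium inserts into the C2–O triflate bond, the A6 phenoxide binds and C–O reductive elimination closes the dioxin. Only the A6 oxygen can reach C2 through a six-membered ring, so the orientation is fixed.

Step 13
Reactants: 24 1-iodo-3,5-dimethoxybenzene
Product: 26 (3,5-dimethoxyphenyl)(2,4,6-trimethoxyphenyl)iodonium 4-methylbenzenesulfonate, via hydroxy(tosyloxy)iodoarene 25 (not isolated)
Conditions: mCPBA, TsOH·H2O, MeCN, rt; then 1,3,5-trimethoxybenzene
Reagents that add atoms: 1,3,5-trimethoxybenzene, COc1cc(OC)cc(OC)c1; 4-methylbenzenesulfonic acid, Cc1ccc(S(=O)(=O)O)cc1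
Why: One-pot oxidation of the aryl iodide to trivalent iodine and arylation of the added electron-rich arene (standard unsymmetrical diaryliodonium synthesis).

Step 14
Reactants: 23 pentacyclic dioxin phenol; 26 ring E iodonium tosylate
Product: 27 hepta-O-protected target (as 23 with A1–O–(3,5-dimethoxyphenyl))
Conditions: K2CO3, MeCN, 50 °C, Ar
Reagents that add atoms: none
Why: Metal-free O-arylation by ligand coupling at trivalent iodine; the trimethoxyphenyl group is too electron-rich to transfer, and A1–OH is the only free hydroxyl.

Step 15
Reactants: 27 hepta-O-protected target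
Product: 28 target, CNP0256302.0
Conditions: BBr3 (excess), CH2Cl2, −78 °C → rt; then MeOH, H2O, Ar
Reagents that add atoms: none
Why: Lewis acid O-dealkylation: boron coordinates each ether oxygen and bromide removes methyl, ethyl and the acetal carbon; aryl–O–aryl, dioxin and furan bonds have no alkyl carbon to attack and should survive.

## Compound list

1 | squaric acid (3,4-dihydroxycyclobut-3-ene-1,2-dione) | OC1=C(O)C(=O)C1=O | starting material
2 | benzyl alcohol | OCc1ccccc1 | starting material
3 | dibenzyl squarate, 3,4-bis(benzyloxy)cyclobut-3-ene-1,2-dione | O=C1C(=O)C(OCc2ccccc2)=C1OCc1ccccc1 | intermediate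
4 | (Z)-1-bromo-2-ethoxyethene | CCO/C=C\Br | starting material
5 | (Z)-2-ethoxyvinyllithium | CCO/C=C\[Li] | intermediate (not isolated)
6 | lithium rac-2,3-bis(benzyloxy)-1-[(Z)-2-ethoxyethenyl]-4-oxocyclobut-2-en-1-olate | O=C1C(OCc2ccccc2)=C(OCc2ccccc2)C1(O[Li])/C=C\OCC | intermediate (not isolated)
7 | rac-2,3-bis(benzyloxy)-4-[(Z)-2-ethoxyethenyl]-4-(methoxymethoxy)cyclobut-2-en-1-one | O=C1C(OCc2ccccc2)=C(OCc2ccccc2)C1(OCOC)/C=C\OCC | intermediate
8 | (3Z,5Z)-2,3-bis(benzyloxy)-6-ethoxy-4-(methoxymethoxy)hexa-1,3,5-trien-1-one (dienylketene) | O=C=C(OCc1ccccc1)/C(OCc1ccccc1)=C(OCOC)\C=C/OCC | intermediate (not isolated)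
9 | rac-2,3-bis(benzyloxy)-6-ethoxy-4-(methoxymethoxy)cyclohexa-2,4-dien-1-one | CCOC1C=C(OCOC)C(OCc2ccccc2)=C(OCc2ccccc2)C1=O | intermediate (not isolated)
10 | 2,3-bis(benzyloxy)-6-ethoxy-4-(methoxymethoxy)phenol | CCOc1cc(OCOC)c(OCc2ccccc2)c(OCc2ccccc2)c1O | intermediate
11 | 5-bromo-4-fluoro-2-methoxybenzaldehyde | O=Cc1cc(Br)c(F)cc1OC | starting material
12 | 3,5-dimethoxyphenol | COc1cc(O)cc(OC)c1 | starting material
13 | 5-bromo-4-(3,5-dimethoxyphenoxy)-2-methoxybenzaldehyde | O=Cc1cc(Br)c(Oc2cc(OC)cc(OC)c2)cc1OC | intermediate
14 | 3,7,9-trimethoxydibenzo[b,d]furan-2-carbaldehyde | O=Cc1cc2c(cc1OC)oc1cc(OC)cc(OC)c12 | intermediate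
15 | 3,7,9-trimethoxydibenzo[b,d]furan-2-yl formate | O=COc1cc2c(cc1OC)oc1cc(OC)cc(OC)c12 | intermediate (not isolated)
16 | 3,7,9-trimethoxydibenzo[b,d]furan-2-ol | Oc1cc2c(cc1OC)oc1cc(OC)cc(OC)c12 | intermediate
17 | 1-iodo-3,7,9-trimethoxydibenzo[b,d]furan-2-ol | Oc1c(I)c2c(cc1OC)oc1cc(OC)cc(OC)c12 | intermediate
18 | 1-iodo-3,7,9-trimethoxydibenzo[b,d]furan-2-yl trifluoromethanesulfonate | O=S(=O)(Oc1c(I)c2c(cc1OC)oc1cc(OC)cc(OC)c12)C(F)(F)F | intermediate
19 | 1-[bis(acetyloxy)iodo]-3,7,9-trimethoxydibenzo[b,d]furan-2-yl trifluoromethanesulfonate | CC(=O)OI(OC(C)=O)c1c(OS(=O)(=O)C(F)(F)F)c(OC)cc2oc3cc(OC)cc(OC)c3c12 | intermediate (not isolated)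
20 | [3,7,9-trimethoxy-2-(trifluoromethanesulfonyloxy)dibenzo[b,d]furan-1-yl](2,4,6-trimethoxyphenyl)iodonium 4-methylbenzenesulfonate | COc1cc(OC)c([I+]c2c(OS(=O)(=O)C(F)(F)F)c(OC)cc3oc4cc(OC)cc(OC)c4c23)c(OC)c1.Cc1ccc(S(=O)(=O)[O-])cc1 | intermediate
21 | 1-[2,3-bis(benzyloxy)-6-ethoxy-4-(methoxymethoxy)phenoxy]-3,7,9-trimethoxydibenzo[b,d]furan-2-yl trifluoromethanesulfonate | CCOc1cc(OCOC)c(OCc2ccccc2)c(OCc2ccccc2)c1Oc1c(OS(=O)(=O)C(F)(F)F)c(OC)cc2oc3cc(OC)cc(OC)c3c12 | intermediate
22 | 1-[6-ethoxy-2,3-dihydroxy-4-(methoxymethoxy)phenoxy]-3,7,9-trimethoxydibenzo[b,d]furan-2-yl trifluoromethanesulfonate | CCOc1cc(OCOC)c(O)c(O)c1Oc1c(OS(=O)(=O)C(F)(F)F)c(OC)cc2oc3cc(OC)cc(OC)c3c12 | intermediate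
23 | pentacyclic dioxin phenol, [1]benzofuro[3,2-a]oxanthrene core with A1–OH, A2–OCH2OCH3, A4–OEt and OMe at C3, C7, C9 | CCOc1cc(OCOC)c(O)c2c1Oc1c(O2)c(OC)cc2oc3cc(OC)cc(OC)c3c12 | intermediate
24 | 1-iodo-3,5-dimethoxybenzene | COc1cc(I)cc(OC)c1 | starting material
25 | 1-[hydroxy(tosyloxy)iodo]-3,5-dimethoxybenzene | COc1cc(cc(OC)c1)I(O)OS(=O)(=O)c1ccc(C)cc1 | intermediate (not isolated)
26 | (3,5-dimethoxyphenyl)(2,4,6-trimethoxyphenyl)iodonium 4-methylbenzenesulfonate | COc1cc(OC)cc([I+]c2c(OC)cc(OC)cc2OC)c1.Cc1ccc(S(=O)(=O)[O-])cc1 | intermediate
27 | hepta-O-protected target: 23 with A1–O–(3,5-dimethoxyphenyl) | CCOc1cc(OCOC)c(Oc2cc(OC)cc(OC)c2)c2c1Oc1c(O2)c(OC)cc2oc3cc(OC)cc(OC)c3c12 | intermediate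
28 | CNP0256302.0: ring E 3,5-dihydroxyphenoxy at A1; OH at A2, A4, C3, C7, C9; dioxin bonds A5–O–C1 and A6–O–C2 | Oc1cc(O)cc(Oc2c(O)cc(O)c3c2Oc2c(O)cc4oc5cc(O)cc(O)c5c4c2O3)c1 | target

## Step count and least certain steps

Total: 15 steps. Longest linear sequence: 11 steps (11 and 12 to 28 through steps 4 to 12, 14 and 15). The ring A branch contributes 8 steps (steps 1 to 3, then 10 to 12, 14 and 15).

Step 3 (key step). Most likely failure: adventitious acid removes the acetal or hydrolyses the enol ether at 110 °C, or traces of water intercept the ketene before it cyclises, because both the allylic acetal and the ketene are highly reactive. Fallback, setting out from 6 and returning at 10: alkoxide 6 is quenched with aqueous NH4Cl to give rac-2,3-bis(benzyloxy)-4-[(Z)-2-ethoxyethenyl]-4-hydroxycyclobut-2-en-1-one F1. This carbinol is used at once and heated in toluene, where the free hydroxyl is an even stronger outward-rotating donor, to give 2,3-bis(benzyloxy)-5-ethoxybenzene-1,4-diol F2. The less hindered hydroxyl of the hydroquinone (the one next to the ring C–H) is then protected with MOMCl and i-Pr2NEt at 0 °C, which gives 10. Differentiation then rests on sterics and not on the electrocyclic event.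

Step 9. Most likely failure: once activated by acid, the trivalent iodine attacks the dimethoxy-substituted ring D of a second molecule instead of the added arene, or the electron-rich core is over-oxidised. Fallback, setting out from 18 and 10 and returning at 21: the iodonium stage is omitted and iodide 18 is coupled directly with phenol 10 in a copper-catalysed Ullmann ether synthesis (CuI, picolinic acid, K3PO4, DMSO, 90 °C). No new compound is made (entry F0).

Step 10. Most likely failure: ligand coupling at the crowded iodine centre is slow, so transfer of the triflyl group from sulfur to the phenoxide, or transfer of the wrong aryl group, competes. Fallback, setting out from 17 and 10 and returning at 21: the C2 oxygen is carried as an allyl ether during the union. Phenol 17 is allylated (allyl bromide, K2CO3, acetone) to 1-iodo-3,7,9-trimethoxy-2-(prop-2-en-1-yloxy)dibenzo[b,d]furan F3. Copper-catalysed Ullmann coupling of this iodide with 10 (CuI, picolinic acid, K3PO4, DMSO, 100 °C) should give 1-[2,3-bis(benzyloxy)-6-ethoxy-4-(methoxymethoxy)phenoxy]-3,7,9-trimethoxy-2-(prop-2-en-1-yloxy)dibenzo[b,d]furan F4. Deallylation with Pd(PPh3)4 (zerovalent palladium) and morpholine then gives 1-[2,3-bis(benzyloxy)-6-ethoxy-4-(methoxymethoxy)phenoxy]-3,7,9-trimethoxydibenzo[b,d]furan-2-ol F5, and triflation of this phenol (Tf2O, pyridine) gives 21.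

Step 12. Most likely failure: the triflyl group migrates to the neighbouring phenoxide, or C–O reductive elimination from the electron-rich arylpalladium is slow and the triflate is reduced or hydrolysed. Fallback, setting out from 21 and returning at 23: the polarity at C2 is inverted. Miyaura borylation of 21 (B2pin2, PdCl2(dppf), KOAc, dioxane, 90 °C) gives 2-{1-[2,3-bis(benzyloxy)-6-ethoxy-4-(methoxymethoxy)phenoxy]-3,7,9-trimethoxydibenzo[b,d]furan-2-yl}-4,4,5,5-tetramethyl-1,3,2-dioxaborolane F6. Hydrogenolysis (H2, Pd/C, EtOAc) gives 4-ethoxy-6-(methoxymethoxy)-3-{[3,7,9-trimethoxy-2-(4,4,5,5-tetramethyl-1,3,2-dioxaborolan-2-yl)dibenzo[b,d]furan-1-yl]oxy}benzene-1,2-diol F7. An intramolecular Chan–Lam etherification mediated by divalent copper (Cu(OAc)2, pyridine, 4 Å sieves, CH2Cl2, limited air) then closes the dioxin to 23; ring size again fixes the orientation.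

Step 15. Most likely failure: incomplete cleavage of the ethyl ether, and oxidative loss of the heptaphenol during work-up and chromatography. Fallback, setting out from 27 and returning at 28: after the BBr3 treatment the crude polyphenol is acetylated without isolation (Ac2O, pyridine) to the heptaacetate of the target F8. This is a stable compound that can be purified and in which any residual ether is easy to detect and separate. Methanolysis under argon (K2CO3 cat., MeOH) then gives 28.

## Further compounds

F1 | step 3 | rac-2,3-bis(benzyloxy)-4-[(Z)-2-ethoxyethenyl]-4-hydroxycyclobut-2-en-1-one | O=C1C(OCc2ccccc2)=C(OCc2ccccc2)C1(O)/C=C\OCC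
F2 | step 3 | 2,3-bis(benzyloxy)-5-ethoxybenzene-1,4-diol | CCOc1cc(O)c(OCc2ccccc2)c(OCc2ccccc2)c1O
F0 | step 9 | none | none
F3 | step 10 | 1-iodo-3,7,9-trimethoxy-2-(prop-2-en-1-yloxy)dibenzo[b,d]furan | C=CCOc1c(I)c2c(cc1OC)oc1cc(OC)cc(OC)c12
F4 | step 10 | 1-[2,3-bis(benzyloxy)-6-ethoxy-4-(methoxymethoxy)phenoxy]-3,7,9-trimethoxy-2-(prop-2-en-1-yloxy)dibenzo[b,d]furan | CCOc1cc(OCOC)c(OCc2ccccc2)c(OCc2ccccc2)c1Oc1c(OCC=C)c(OC)cc2oc3cc(OC)cc(OC)c3c12
F5 | step 10 | 1-[2,3-bis(benzyloxy)-6-ethoxy-4-(methoxymethoxy)phenoxy]-3,7,9-trimethoxydibenzo[b,d]furan-2-ol | CCOc1cc(OCOC)c(OCc2ccccc2)c(OCc2ccccc2)c1Oc1c(O)c(OC)cc2oc3cc(OC)cc(OC)c3c12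
F6 | step 12 | 2-{1-[2,3-bis(benzyloxy)-6-ethoxy-4-(methoxymethoxy)phenoxy]-3,7,9-trimethoxydibenzo[b,d]furan-2-yl}-4,4,5,5-tetramethyl-1,3,2-dioxaborolane | CCOc1cc(OCOC)c(OCc2ccccc2)c(OCc2ccccc2)c1Oc1c(B2OC(C)(C)C(C)(C)O2)c(OC)cc2oc3cc(OC)cc(OC)c3c12
F7 | step 12 | 4-ethoxy-6-(methoxymethoxy)-3-{[3,7,9-trimethoxy-2-(4,4,5,5-tetramethyl-1,3,2-dioxaborolan-2-yl)dibenzo[b,d]furan-1-yl]oxy}benzene-1,2-diol | CCOc1cc(OCOC)c(O)c(O)c1Oc1c(B2OC(C)(C)C(C)(C)O2)c(OC)cc2oc3cc(OC)cc(OC)c3c12
F8 | step 15 | heptaacetate of the target (acetate on each of the seven phenolic oxygens) | CC(=O)Oc1cc(OC(C)=O)cc(Oc2c(OC(C)=O)cc(OC(C)=O)c3c2Oc2c(OC(C)=O)cc4oc5cc(OC(C)=O)cc(OC(C)=O)c5c4c2O3)c1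
A1 | alternative 1 | 1,3-dimethoxydibenzo[b,d]furan-2,7,9-triol | COc1cc2oc3cc(O)cc(O)c3c2c(OC)c1O
A2 | alternative 1 | 2,6-dimethoxy-1,4-benzoquinone | COC1=CC(=O)C=C(OC)C1=O
A3 | alternative 1 | phloroglucinol (benzene-1,3,5-triol) | Oc1cc(O)cc(O)c1
A4 | alternative 2 | heptamethyl ether of the target | COc1cc(OC)cc(Oc2c(OC)cc(OC)c3c2Oc2c(OC)cc4oc5cc(OC)cc(OC)c5c4c2O3)c1
A5 | alternative 2 | 3,7,9-trimethoxydibenzo[b,d]furan-1,2-dione | COC1=Cc2oc3cc(OC)cc(OC)c3c2C(=O)C1=O
A6 | alternative 2 | 3-(3,5-dimethoxyphenoxy)-4,6-dimethoxybenzyne | COC1=C(Oc2cc(OC)cc(OC)c2)C#CC(OC)=C1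
A7 | alternative 3 | 2-(benzyloxy)-1,3-dimethoxydibenzo[b,d]furan-7,9-diol | COc1cc2oc3cc(O)cc(O)c3c2c(OC)c1OCc1ccccc1
A8 | alternative 3 | methyl 2-[3-acetyl-5-(benzyloxy)-4,6-dimethoxy-1-benzofuran-2-yl]acetate | COC(=O)Cc1oc2cc(OC)c(OCc3ccccc3)c(OC)c2c1C(C)=O
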